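**Plan**

1. Retrosynthesis: the first cut is the bond from ring B C4 (para to the ether oxygen) to the carbinol carbon C1, which opens the 22-membered ring to an aryl iodide and a C1 aldehyde. Further cuts are the C8=C9 E-alkene (sulfone + aldehyde), the ring A–C14 bond (aryl bromide + alkylborane), the ring B C4–iodine bond (back to C–H) and the diaryl ether C–O bond.
2. Forward: the diaryl ether with both rings is made first and its methyl ethers are exchanged for silyl ethers. A six-carbon ester arm is put on ring A, iodine on ring B C4, and the arm is extended through the E-alkene to the C1 aldehyde. The macrocycle is closed last, then the silyl ethers are removed.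
3. Stereochemistry: the E-alkene comes from a Julia–Kocienski olefination. The only stereocentre (R, benzylic carbinol) is created in the ring closure under control of a chiral sulfonamide–oxazoline ligand on chromium.
4. Enabling feature: ring B C4 is the only aromatic carbon flanked by two C–H (C3–H and C5–H). C–H borylation therefore picks it alone, and an aryl–metal there is not hindered by the C2/C6 silyl ethers. The carbinol carbon is the sole stereocentre and carries an unbranched CH2 chain, so it can be an aldehyde carbon; the diaryl ether hinge and the E-alkene stiffen the 14-carbon tether.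

Key step: step 11

Assumption: the (S)-configured ligand L* is taken to deliver the aryl group to the Si face of the aldehyde, which gives the (R)-carbinol. The sense is to be confirmed on an open-chain model (aryl iodide plus octanal); if it is opposite, the (R)-ligand is used under the same conditions.

Abbreviations: TIPS = triisopropylsilyl; L* = (S)-N-[2-(4-isopropyl-4,5-dihydro-1,3-oxazol-2-yl)-6-methylphenyl]methanesulfonamide; 9-BBN = 9-borabicyclo[3.3.1]nonane; pin = pinacolato.

**Route**

Step 1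
Reactants: 1 ethyl 8-bromooctanoate; 2 1-phenyl-1H-tetrazole-5-thiol
Product: 3 ethyl 8-[(1-phenyl-1H-tetrazol-5-yl)sulfanyl]octanoate
Conditions: K2CO3, acetone, reflux
Reagents that add atoms: none
Why: SN2 S-alkylation of the tetrazolethiolate by the primary bromide should be clean and leaves the ester untouched.

Step 2
Reactants: 3 ethyl 8-[(1-phenyl-1H-tetrazol-5-yl)sulfanyl]octanoate
Product: 4 ethyl 8-[(1-phenyl-1H-tetrazol-5-yl)sulfonyl]octanoate
Conditions: (NH4)6Mo7O24·4H2O (10 mol%), 30% aq. H2O2, EtOH, 0 °C to rt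
Reagents that add atoms: hydrogen peroxide, OO
Why: Molybdate-catalysed peroxide oxidation takes the sulfide to the sulfone needed for the Julia–Kocienski olefination without touching the ester.

Step 3
Reactants: 5 2,6-dimethoxyphenol; 6 1-bromo-3-iodo-5-methoxybenzene
Product: 7 2-(3-bromo-5-methoxyphenoxy)-1,3-dimethoxybenzene
Conditions: CuI (10 mol%), picolinic acid (20 mol%), K3PO4, DMSO, 80 °C, argon
Reagents that add atoms: none
Why: Ullmann-type C–O coupling with the picolinic acid system suits a doubly ortho-substituted phenol; the carbon–iodine bond reacts well before the carbon–bromine bond, so the bromide is kept as the later coupling handle, and exclusion of air suppresses oxidative dimerisation of the phenol.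

Step 4
Reactants: 7 2-(3-bromo-5-methoxyphenoxy)-1,3-dimethoxybenzene
Product: 8 2-(3-bromo-5-hydroxyphenoxy)benzene-1,3-diol
Conditions: BBr3, CH2Cl2, −78 °C to rt; then MeOH, H2O
Reagents that add atoms: none
Why: BBr3 cleaves the three aryl methyl ethers while the diaryl ether and the aryl bromide are inert; it is done here, before any alkene or benzylic alcohol is present.

Step 5
Reactants: 8 2-(3-bromo-5-hydroxyphenoxy)benzene-1,3-diol
Product: 9 2-[3-bromo-5-(TIPS-oxy)phenoxy]-1,3-bis(TIPS-oxy)benzene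
Conditions: TIPSOTf, 2,6-lutidine, CH2Cl2, 0 °C to rt
Reagents that add atoms: triisopropylsilyl trifluoromethanesulfonate, CC(C)[Si](OS(=O)(=O)C(F)(F)F)(C(C)C)C(C)C
Why: The silyl triflate silylates even the two phenols next to the ether oxygen; aryl TIPS ethers should survive aqueous base, KN(SiMe3)2 and iBu2AlH and come off with fluoride at the end.

Step 6
Reactants: 9 2-[3-bromo-5-(TIPS-oxy)phenoxy]-1,3-bis(TIPS-oxy)benzene; 10 methyl hex-5-enoate
Product: 12 methyl 6-[3-[2,6-bis(TIPS-oxy)phenoxy]-5-(TIPS-oxy)phenyl]hexanoate, via alkyl-9-BBN borane 11 (not isolated)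
Conditions: 10, 9-BBN, THF, 0 °C to rt; then 9, PdCl2(dppf) (5 mol%), aq. K3PO4, THF/DMF, 50 °C
Reagents that add atoms: none
Why: Anti-Markovnikov hydroboration of the terminal alkene followed by B-alkyl Suzuki–Miyaura coupling at the only carbon–halogen bond joins C9–C14 to ring A; the ester is inert to 9-BBN.

Step 7
Reactants: 12 methyl 6-[3-[2,6-bis(TIPS-oxy)phenoxy]-5-(TIPS-oxy)phenyl]hexanoate
Product: 14 methyl 6-[3-[4-iodo-2,6-bis(TIPS-oxy)phenoxy]-5-(TIPS-oxy)phenyl]hexanoate, via aryl pinacol boronate 13 (not isolated)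
Conditions: [Ir(OMe)(cod)]2 (2 mol%), 4,4′-di-tert-butyl-2,2′-bipyridine (4 mol%), B2pin2, THF, 80 °C; solvent removed; then CuI (10 mol%), 1,10-phenanthroline (20 mol%), KI, THF/MeOH/H2O, air, 80 °C
Reagents that add atoms: potassium iodide, [K+].[I-]
Why: Sterically controlled iridium-catalysed C–H borylation should occur only at ring B C4, the one aromatic C–H with two ortho hydrogens (all three ring A C–H lie between two substituents, ring B C3–H and C5–H are ortho to OTIPS), and copper-mediated iododeboronation then gives the aryl iodide.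

Step 8
Reactants: 14 methyl 6-[3-[4-iodo-2,6-bis(TIPS-oxy)phenoxy]-5-(TIPS-oxy)phenyl]hexanoate
Product: 15 6-[3-[4-iodo-2,6-bis(TIPS-oxy)phenoxy]-5-(TIPS-oxy)phenyl]hexanal
Conditions: iBu2AlH (1.1 equiv), CH2Cl2, −78 °C; aq. potassium sodium tartrate
Reagents that add atoms: none
Why: Partial reduction of the methyl ester at −78 °C stops at the aluminium hemiacetal, which releases the aldehyde on work-up; the aryl iodide and silyl ethers are inert.

Step 9
Reactants: 15 6-[3-[4-iodo-2,6-bis(TIPS-oxy)phenoxy]-5-(TIPS-oxy)phenyl]hexanal; 4 ethyl 8-[(1-phenyl-1H-tetrazol-5-yl)sulfonyl]octanoate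
Product: 16 ethyl (E)-14-[3-[4-iodo-2,6-bis(TIPS-oxy)phenoxy]-5-(TIPS-oxy)phenyl]tetradec-8-enoate
Conditions: KN(SiMe3)2 added to 4 and 15, DME, −60 °C to rt
Reagents that add atoms: none
Why: Julia–Kocienski olefination; with the potassium counter-ion in DME the anti adduct of the phenyltetrazolyl sulfone anion is favoured, and Smiles rearrangement with anti elimination of SO2 and the tetrazolate should give the E-alkene C8=C9.

Step 10
Reactants: 16 ethyl (E)-14-[3-[4-iodo-2,6-bis(TIPS-oxy)phenoxy]-5-(TIPS-oxy)phenyl]tetradec-8-enoate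
Product: 17 (E)-14-[3-[4-iodo-2,6-bis(TIPS-oxy)phenoxy]-5-(TIPS-oxy)phenyl]tetradec-8-enal
Conditions: iBu2AlH (1.1 equiv), CH2Cl2, −78 °C; aq. potassium sodium tartrate
Reagents that add atoms: none
Why: The same low-temperature partial ester reduction gives the C1 aldehyde; the isolated alkene and the aryl iodide are not touched by the hydride.

Step 11
Reactants: 17 (E)-14-[3-[4-iodo-2,6-bis(TIPS-oxy)phenoxy]-5-(TIPS-oxy)phenyl]tetradec-8-enal
Product: 18 tris-TIPS ether of the target (22-membered ring; R at the benzylic carbinol; E-alkene; free secondary OH)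
Conditions: CrCl2 (6 equiv), L* (6.6 equiv), Et3N (6.6 equiv), THF/MeCN, rt; NiCl2(2,9-dimethyl-1,10-phenanthroline) (0.3 equiv); 17 added over 12 h to 2 mM, rt
Reagents that add atoms: none
Why: Proposed new method: zerovalent nickel inserts into the carbon–iodine bond at ring B C4, the aryl group passes to ligand-bound trivalent chromium, and the arylchromium adds to the tethered aldehyde through a closed transition state with the aldehyde oxygen on chromium (Nozaki–Hiyama–Kishi reaction run with a chiral ligand). The closest known reactions are ligand-controlled Ni/Cr macrocyclisations of alkenyl iodides onto aldehydes and Ni/Cr additions of aryl iodides to aldehydes; an enantioselective macrocyclising aryl addition has not been shown. The 22-membered ring closes by 22-exo-trig 1,2-addition of the aryl–chromium bond to the aldehyde carbon, helped by the diaryl ether hinge and the E-alkene, which limit the freedom of the tether. The single new stereocentre is set by the chiral ligand on chromium, taken to expose the Si face of the aldehyde (R); the substrate has no other stereocentre and exerts no bias. The step needs addition to the aldehyde only, which the organochromium secures since it does not attack silyl ethers, the alkene or the diaryl ether, and it needs ring closure over dimerisation, which slow addition at high dilution secures. C4 has no ortho substituent, so neither nickel insertion nor the addition is blocked by the OTIPS groups at C2 and C6.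

Step 12
Reactants: 18 tris-TIPS ether of the target
Product: 19 target
Conditions: Bu4NF, AcOH, THF, 0 °C to rt, degassed
Reagents that add atoms: none
Why: Fluoride cleaves the three aryl silyl ethers (phenoxide leaving groups) under buffered conditions that leave the benzylic alcohol, its configuration and the E-alkene untouched.

**Compound list**

1 | ethyl 8-bromooctanoate | CCOC(=O)CCCCCCCBr | starting material
2 | 1-phenyl-1H-tetrazole-5-thiol | Sc1nnnn1-c1ccccc1 | starting material
3 | ethyl 8-[(1-phenyl-1H-tetrazol-5-yl)sulfanyl]octanoate | CCOC(=O)CCCCCCCSc1nnnn1-c1ccccc1 | intermediate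
4 | ethyl 8-[(1-phenyl-1H-tetrazol-5-yl)sulfonyl]octanoate | CCOC(=O)CCCCCCCS(=O)(=O)c1nnnn1-c1ccccc1 | intermediate
5 | 2,6-dimethoxyphenol | COc1cccc(OC)c1O | starting material
6 | 1-bromo-3-iodo-5-methoxybenzene | COc1cc(Br)cc(I)c1 | starting material
7 | 2-(3-bromo-5-methoxyphenoxy)-1,3-dimethoxybenzene | COc1cc(Br)cc(Oc2c(OC)cccc2OC)c1 | intermediate
8 | 2-(3-bromo-5-hydroxyphenoxy)benzene-1,3-diol | Oc1cc(Br)cc(Oc2c(O)cccc2O)c1 | intermediate
9 | 2-[3-bromo-5-(TIPS-oxy)phenoxy]-1,3-bis(TIPS-oxy)benzene | Brc1cc(O[Si](C(C)C)(C(C)C)C(C)C)cc(Oc2c(O[Si](C(C)C)(C(C)C)C(C)C)cccc2O[Si](C(C)C)(C(C)C)C(C)C)c1 | intermediate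
10 | methyl hex-5-enoate | COC(=O)CCCC=C | starting material
11 | methyl 6-(9-borabicyclo[3.3.1]nonan-9-yl)hexanoate | COC(=O)CCCCCB1C2CCCC1CCC2 | intermediate
12 | methyl 6-[3-[2,6-bis(TIPS-oxy)phenoxy]-5-(TIPS-oxy)phenyl]hexanoate | COC(=O)CCCCCc1cc(O[Si](C(C)C)(C(C)C)C(C)C)cc(Oc2c(O[Si](C(C)C)(C(C)C)C(C)C)cccc2O[Si](C(C)C)(C(C)C)C(C)C)c1 | intermediate
13 | methyl 6-[3-[4-(4,4,5,5-tetramethyl-1,3,2-dioxaborolan-2-yl)-2,6-bis(TIPS-oxy)phenoxy]-5-(TIPS-oxy)phenyl]hexanoate | COC(=O)CCCCCc1cc(O[Si](C(C)C)(C(C)C)C(C)C)cc(Oc2c(O[Si](C(C)C)(C(C)C)C(C)C)cc(B3OC(C)(C)C(C)(C)O3)cc2O[Si](C(C)C)(C(C)C)C(C)C)c1 | intermediate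
14 | methyl 6-[3-[4-iodo-2,6-bis(TIPS-oxy)phenoxy]-5-(TIPS-oxy)phenyl]hexanoate | COC(=O)CCCCCc1cc(O[Si](C(C)C)(C(C)C)C(C)C)cc(Oc2c(O[Si](C(C)C)(C(C)C)C(C)C)cc(I)cc2O[Si](C(C)C)(C(C)C)C(C)C)c1 | intermediate
15 | 6-[3-[4-iodo-2,6-bis(TIPS-oxy)phenoxy]-5-(TIPS-oxy)phenyl]hexanal | O=CCCCCCc1cc(O[Si](C(C)C)(C(C)C)C(C)C)cc(Oc2c(O[Si](C(C)C)(C(C)C)C(C)C)cc(I)cc2O[Si](C(C)C)(C(C)C)C(C)C)c1 | intermediate
16 | ethyl (E)-14-[3-[4-iodo-2,6-bis(TIPS-oxy)phenoxy]-5-(TIPS-oxy)phenyl]tetradec-8-enoate | CCOC(=O)CCCCCC/C=C/CCCCCc1cc(O[Si](C(C)C)(C(C)C)C(C)C)cc(Oc2c(O[Si](C(C)C)(C(C)C)C(C)C)cc(I)cc2O[Si](C(C)C)(C(C)C)C(C)C)c1 | intermediate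
17 | (E)-14-[3-[4-iodo-2,6-bis(TIPS-oxy)phenoxy]-5-(TIPS-oxy)phenyl]tetradec-8-enal | O=CCCCCCC/C=C/CCCCCc1cc(O[Si](C(C)C)(C(C)C)C(C)C)cc(Oc2c(O[Si](C(C)C)(C(C)C)C(C)C)cc(I)cc2O[Si](C(C)C)(C(C)C)C(C)C)c1 | intermediate
18 | tris-TIPS ether of the target: 22-membered ring in which the (R)-CH(OH) carbon sits on ring B C4, a 14-carbon chain with an E-alkene at C8=C9 ends on ring A, and all three phenols are TIPS ethers | CC(C)[Si](C(C)C)(C(C)C)Oc1cc2cc(c1)Oc1c(O[Si](C(C)C)(C(C)C)C(C)C)cc(cc1O[Si](C(C)C)(C(C)C)C(C)C)[C@H](O)CCCCCC/C=C/CCCCC2 | intermediate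
19 | target, (R)-carbinol, E-alkene | Oc1cc2cc(c1)Oc1c(O)cc(cc1O)[C@H](O)CCCCCC/C=C/CCCCC2 | target

**Step count and risks**

Total step count: 12. Longest linear sequence: 10 steps (steps 3 to 12).

Steps most likely to fail:

1. Step 11 (bears the label). The aryl transfer may show poor or reversed facial selectivity, and slow aryl transfer to chromium may let hydrodeiodination or dimerisation compete. Fallback, from 17 back to 18: the ring is closed without chiral ligand by the parent Ni/Cr-mediated aryl iodide–aldehyde coupling (CrCl2, NiCl2 cat., DMSO, rt, high dilution) to the racemic macrocyclic alcohol F1. Dess–Martin periodinane then gives the macrocyclic aryl ketone F2. Reduction with (S)-2-methyl-CBS-oxazaborolidine and catecholborane in toluene at −78 °C, a reagent-controlled reduction of an aryl alkyl ketone that leaves the alkene alone, should give the (R)-alcohol 18.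

2. Step 7. C–H borylation may be incomplete beside the bulky silyl ethers, and protodeboronation or silyl ether loss may occur in the hot aqueous copper stage. Fallback, from 5 back to 14: the halogen is placed at the phenol stage, where C4 is para-activated. Bromination of 5 (NBS, catalytic NaH, CHCl3, −45 °C) gives 4-bromo-2,6-dimethoxyphenol F3. Ullmann coupling as in step 3 with an excess of 1,3-diiodo-5-methoxybenzene gives 5-bromo-2-(3-iodo-5-methoxyphenoxy)-1,3-dimethoxybenzene F4. BBr3 gives 5-bromo-2-(3-hydroxy-5-iodophenoxy)benzene-1,3-diol F5, and TIPSOTf with 2,6-lutidine gives 5-bromo-2-[3-iodo-5-(TIPS-oxy)phenoxy]-1,3-bis(TIPS-oxy)benzene F6. Suzuki coupling with borane 11 at the carbon–iodine bond only (PdCl2(dppf), aq. K3PO4, rt) gives methyl 6-[3-[4-bromo-2,6-bis(TIPS-oxy)phenoxy]-5-(TIPS-oxy)phenyl]hexanoate F7. Copper-catalysed halide exchange (CuI, NaI, trans-N,N′-dimethylcyclohexane-1,2-diamine, dioxane, 110 °C) then gives 14.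

3. Step 9. Some Z-alkene may form and be hard to remove at this stage, and the base may cause self-condensation of the ester-bearing sulfone or aldol reaction of the aldehyde. Fallback, from 4 and 9 back to 16: the olefination is moved to small fragments. Sulfone 4 and hex-5-enal (KN(SiMe3)2, DME, −60 °C) give ethyl (E)-tetradeca-8,13-dienoate F8, which can be freed of Z isomer on AgNO3-impregnated silica. 9-BBN adds to the terminal alkene only, giving ethyl (E)-14-(9-borabicyclo[3.3.1]nonan-9-yl)tetradec-8-enoate F9. Suzuki coupling with bromide 9 as in step 6 gives ethyl (E)-14-[3-[2,6-bis(TIPS-oxy)phenoxy]-5-(TIPS-oxy)phenyl]tetradec-8-enoate F10. Borylation and iodination as in step 7 (EtOH in place of MeOH), through the aryl pinacol boronate F11, give 16. The isolated E-alkene is expected to react much more slowly with the iridium boryl catalyst than the unhindered arene C–H, but this tolerance would have to be checked.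

**Further compounds**

F1 | step 11 | racemic tris-TIPS macrocyclic alcohol (18 without defined configuration at the carbinol) | CC(C)[Si](C(C)C)(C(C)C)Oc1cc2cc(c1)Oc1c(O[Si](C(C)C)(C(C)C)C(C)C)cc(cc1O[Si](C(C)C)(C(C)C)C(C)C)C(O)CCCCCC/C=C/CCCCC2
F2 | step 11 | tris-TIPS macrocyclic aryl ketone (C1 carbonyl on ring B C4, E-alkene) | CC(C)[Si](C(C)C)(C(C)C)Oc1cc2cc(c1)Oc1c(O[Si](C(C)C)(C(C)C)C(C)C)cc(cc1O[Si](C(C)C)(C(C)C)C(C)C)C(=O)CCCCCC/C=C/CCCCC2
F3 | step 7 | 4-bromo-2,6-dimethoxyphenol | COc1cc(Br)cc(OC)c1O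
F4 | step 7 | 5-bromo-2-(3-iodo-5-methoxyphenoxy)-1,3-dimethoxybenzene | COc1cc(I)cc(Oc2c(OC)cc(Br)cc2OC)c1
F5 | step 7 | 5-bromo-2-(3-hydroxy-5-iodophenoxy)benzene-1,3-diol | Oc1cc(I)cc(Oc2c(O)cc(Br)cc2O)c1
F6 | step 7 | 5-bromo-2-[3-iodo-5-(TIPS-oxy)phenoxy]-1,3-bis(TIPS-oxy)benzene | Ic1cc(O[Si](C(C)C)(C(C)C)C(C)C)cc(Oc2c(O[Si](C(C)C)(C(C)C)C(C)C)cc(Br)cc2O[Si](C(C)C)(C(C)C)C(C)C)c1
F7 | step 7 | methyl 6-[3-[4-bromo-2,6-bis(TIPS-oxy)phenoxy]-5-(TIPS-oxy)phenyl]hexanoate | COC(=O)CCCCCc1cc(O[Si](C(C)C)(C(C)C)C(C)C)cc(Oc2c(O[Si](C(C)C)(C(C)C)C(C)C)cc(Br)cc2O[Si](C(C)C)(C(C)C)C(C)C)c1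
F8 | step 9 | ethyl (E)-tetradeca-8,13-dienoate | CCOC(=O)CCCCCC/C=C/CCCC=C
F9 | step 9 | ethyl (E)-14-(9-borabicyclo[3.3.1]nonan-9-yl)tetradec-8-enoate | CCOC(=O)CCCCCC/C=C/CCCCCB1C2CCCC1CCC2
F10 | step 9 | ethyl (E)-14-[3-[2,6-bis(TIPS-oxy)phenoxy]-5-(TIPS-oxy)phenyl]tetradec-8-enoate | CCOC(=O)CCCCCC/C=C/CCCCCc1cc(O[Si](C(C)C)(C(C)C)C(C)C)cc(Oc2c(O[Si](C(C)C)(C(C)C)C(C)C)cccc2O[Si](C(C)C)(C(C)C)C(C)C)c1
F11 | step 9 | ethyl (E)-14-[3-[4-(4,4,5,5-tetramethyl-1,3,2-dioxaborolan-2-yl)-2,6-bis(TIPS-oxy)phenoxy]-5-(TIPS-oxy)phenyl]tetradec-8-enoate | CCOC(=O)CCCCCC/C=C/CCCCCc1cc(O[Si](C(C)C)(C(C)C)C(C)C)cc(Oc2c(O[Si](C(C)C)(C(C)C)C(C)C)cc(B3OC(C)(C)C(C)(C)O3)cc2O[Si](C(C)C)(C(C)C)C(C)C)c1
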